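## Retrosynthetic overview

1. Target 25 ⇐ 24 ⇐ 23 (C1 desilylation, C3 acetylation). The ten-membered carbocycle is closed last, at C3–C4, by a ligand-controlled Ni/Cr-catalysed alkenyl iodide–aldehyde coupling of seco-aldehyde 22, which also sets C3.
2. 22 ⇐ 19 by Mitsunobu tigloylation with inversion at C8. 19 ⇐ butenolide 8 + enal 17 by zinc Barbier allylation (C7–C8 bond, C7 and C8 set, α-methylene lactone unveiled).
3. Butenolide 8 (C4–C7, C11–C13, C15) ⇐ ring-closing metathesis of the 2-(bromomethyl)acrylate of dienol 5 ⇐ asymmetric vinylation of (Z)-3-iodobut-2-enal ⇐ but-2-yn-1-ol.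
4. Enal 17 (C8–C10, C14, C1–C3) ⇐ catalytic asymmetric Ni/Cr coupling of (E)-enol triflate 10 (from methyl acetoacetate) with 3,3-dimethoxypropanal 13 (sets C1).
5. Ring order: butenolide (metathesis) → α-methylene-γ-lactone (allyl transposition in the Barbier step) → ten-membered carbocycle (Ni/Cr closure).

Assumption: atom labels C1–C15 are germacrane positions of the target (lactone O on C6, tiglate on C8, acetate on C3, free OH on C1, C14 on C10, C15 on C4); the target is (1S,3S,6R,7S,8R), 4Z, 9E.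
Assumption: L* is (R)-N-[2-(4-isopropyl-4,5-dihydro-1,3-oxazol-2-yl)-6-methylphenyl]methanesulfonamide and is taken to direct alkenyl transfer to the Re face of aliphatic aldehyde 13; if a model coupling shows the opposite sense, its enantiomer is used in step 8. The ligand enantiomer for step 15 is found in a model coupling of its own.
Assumption: metal alkoxides that are only protonated on aqueous work-up are not numbered.

## Route

Step 1
Reactants: 1 but-2-yn-1-ol
Product: 3 (2Z)-3-iodobut-2-en-1-ol, via cyclic alkenylaluminate 2 (not isolated)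
Conditions: NaAlH2(OCH2CH2OCH3)2 (1.5 equiv), THF, 0 °C to rt; then I2, THF, −78 to 0 °C
Reagents that add atoms: iodine, II
Why: Hydroxyl-directed trans-hydroalumination places aluminium on C3 inside a five-membered alkoxyaluminate, and iodinolysis of the C–Al bond with retention gives the Z-iodoalkene (future C4=C5, iodine cis to C6).

Step 2
Reactants: 3 (2Z)-3-iodobut-2-en-1-ol
Product: 4 (2Z)-3-iodobut-2-enal
Conditions: MnO2 (15 equiv), CH2Cl2, rt, dark; used at once
Reagents that add atoms: none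
Why: Allylic oxidation with manganese dioxide gives the enal without touching the alkene geometry or the C–I bond.

Step 3
Reactants: 4 (2Z)-3-iodobut-2-enal
Product: 5 (3S,4Z)-5-iodohexa-1,4-dien-3-ol
Conditions: (CH2=CH)2Zn (from CH2=CHMgBr and ZnCl2, salts removed with 1,4-dioxane), (−)-MIB (10 mol %), toluene/hexane, −30 to 0 °C
Reagents that add atoms: vinylmagnesium bromide, C=C[Mg]Br (transferred as divinylzinc, C=C[Zn]C=C)
Why: Amino-alcohol-catalysed organozinc addition to an aldehyde: the (−)-MIB–zinc complex delivers vinyl to the Si face of the enal, as it does for aryl and α,β-unsaturated aldehydes, setting C6 (3S in the dienol).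

Step 4
Reactants: 5 (3S,4Z)-5-iodohexa-1,4-dien-3-ol; 6 2-(bromomethyl)prop-2-enoic acid
Product: 7 (3S,4Z)-5-iodohexa-1,4-dien-3-yl 2-(bromomethyl)prop-2-enoate
Conditions: DCC, DMAP (5 mol %), CH2Cl2, 0 °C
Reagents that add atoms: none
Why: Steglich esterification at 0 °C acylates the bis-allylic alcohol without ionising it and with little attack of DMAP on the allylic bromide.

Step 5
Reactants: 7 (3S,4Z)-5-iodohexa-1,4-dien-3-yl 2-(bromomethyl)prop-2-enoate
Product: 8 (5S)-3-(bromomethyl)-5-[(1Z)-2-iodoprop-1-en-1-yl]furan-2(5H)-one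
Conditions: second-generation Grubbs catalyst RuCl2(=CHPh)(H2IMes)(PCy3) (5 mol %), toluene, 80 °C, argon sparge
Reagents that add atoms: none
Why: Ring-closing metathesis between the vinyl group and the 1,1-disubstituted acrylate closes the butenolide with loss of ethene; the trisubstituted iodoalkene and the carbinol centre are untouched.

Step 6
Reactants: 9 methyl 3-oxobutanoate
Product: 10 methyl (2E)-3-{[(trifluoromethyl)sulfonyl]oxy}but-2-enoate
Conditions: Tf2O, aqueous Me4NOH, hexanes, 5 °C to rt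
Reagents that add atoms: trifluoromethanesulfonic anhydride, O=S(=O)(OS(=O)(=O)C(F)(F)F)C(F)(F)F
Why: O-triflation of the tetramethylammonium enolate, which has no chelating counter-ion and reacts from its extended form, gives the E-enol triflate (triflate trans to the ester) and so fixes the C9=C10 geometry.

Step 7
Reactants: 11 3,3-dimethoxypropanenitrile
Product: 13 3,3-dimethoxypropanal, via N-aluminoimine 12 (not isolated)
Conditions: i-Bu2AlH (1.1 equiv), CH2Cl2, −78 °C; then aqueous KNaC4H4O6, 0 °C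
Reagents that add atoms: water, O
Why: Nitrile half-reduction: i-Bu2AlH adds once to give a stable N-aluminoimine that is hydrolysed to the aldehyde on buffered work-up, and the dimethyl acetal survives.

Step 8
Reactants: 10 methyl (2E)-3-{[(trifluoromethyl)sulfonyl]oxy}but-2-enoate; 13 3,3-dimethoxypropanal
Product: 14 methyl (2E,4S)-4-hydroxy-6,6-dimethoxy-3-methylhex-2-enoate
Conditions: CrCl2 (10 mol %), L* (11 mol %), 1,8-bis(dimethylamino)naphthalene (11 mol %), NiCl2(2,9-dimethyl-1,10-phenanthroline) (2 mol %), Mn powder (2 equiv), (C5H5)2ZrCl2 (1.1 equiv), LiCl (2 equiv), MeCN, rt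
Reagents that add atoms: none
Why: Catalytic asymmetric Nozaki–Hiyama–Kishi coupling: zerovalent nickel inserts into the C–OTf bond with retention, the alkenyl group passes to sulfonamide-ligated trivalent chromium and adds to the Re face of 13 to set C1 (4S), and the E-geometry keeps the γ-hydroxy ester from lactonising.

Step 9
Reactants: 14 methyl (2E,4S)-4-hydroxy-6,6-dimethoxy-3-methylhex-2-enoate
Product: 15 methyl (2E,4S)-4-{[tert-butyl(dimethyl)silyl]oxy}-6,6-dimethoxy-3-methylhex-2-enoate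
Conditions: TBSCl, imidazole, DMF, rt
Reagents that add atoms: tert-butyldimethylsilyl chloride, CC(C)(C)[Si](C)(C)Cl
Why: Standard silyl ether formation on the secondary allylic alcohol, needed so that only the C8 hydroxyl is free in step 13.

Step 10
Reactants: 15 methyl (2E,4S)-4-{[tert-butyl(dimethyl)silyl]oxy}-6,6-dimethoxy-3-methylhex-2-enoate
Product: 16 (2E,4S)-4-{[tert-butyl(dimethyl)silyl]oxy}-6,6-dimethoxy-3-methylhex-2-en-1-ol
Conditions: i-Bu2AlH (2.5 equiv), CH2Cl2, −78 °C; aqueous KNaC4H4O6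
Reagents that add atoms: none
Why: 1,2-Reduction of the conjugated ester by i-Bu2AlH gives the allylic alcohol and leaves the acetal and silyl ether intact.

Step 11
Reactants: 16 (2E,4S)-4-{[tert-butyl(dimethyl)silyl]oxy}-6,6-dimethoxy-3-methylhex-2-en-1-ol
Product: 17 (2E,4S)-4-{[tert-butyl(dimethyl)silyl]oxy}-6,6-dimethoxy-3-methylhex-2-enal
Conditions: MnO2 (15 equiv), CH2Cl2, rt
Reagents that add atoms: none
Why: Allylic oxidation with manganese dioxide gives the E-enal without epimerising the γ-silyloxy centre.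

Step 12
Reactants: 8 (5S)-3-(bromomethyl)-5-[(1Z)-2-iodoprop-1-en-1-yl]furan-2(5H)-one; 17 (2E,4S)-4-{[tert-butyl(dimethyl)silyl]oxy}-6,6-dimethoxy-3-methylhex-2-enal
Product: 19 (4R,5S)-4-[(1S,2E,4S)-4-{[tert-butyl(dimethyl)silyl]oxy}-1-hydroxy-6,6-dimethoxy-3-methylhex-2-en-1-yl]-5-[(1Z)-2-iodoprop-1-en-1-yl]-3-methylideneoxolan-2-one, via allylzinc bromide 18 (not isolated)
Conditions: 8 (1.3 equiv), Zn dust (3 equiv), THF/saturated aqueous NH4Cl (3:1), 0 °C to rt
Reagents that add atoms: none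
Why: Zinc Barbier allylation: the allylzinc reacts through its γ-carbon (C7) in a chair Zimmerman–Traxler transition state on the face anti to the C6 alkenyl group, giving the trans-lactone with the exocyclic methylene and the 8S carbinol, which is the C8 epimer that step 13 inverts.

Step 13
Reactants: 19 Barbier adduct (name as in step 12); 20 (2E)-2-methylbut-2-enoic acid (tiglic acid)
Product: 21 (1R,2E,4S)-4-{[tert-butyl(dimethyl)silyl]oxy}-1-{(2S,3R)-2-[(1Z)-2-iodoprop-1-en-1-yl]-4-methylidene-5-oxooxolan-3-yl}-6,6-dimethoxy-3-methylhex-2-en-1-yl (2E)-2-methylbut-2-enoate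
Conditions: PPh3, DIAD, toluene, 0 °C to rt
Reagents that add atoms: none
Why: Mitsunobu esterification: SN2 attack of tiglate on the alkoxyphosphonium inverts C8 to the required 8R (8β) configuration and installs the ester in the same operation.

Step 14
Reactants: 21 tiglate (name as in step 13)
Product: 22 (1R,2E,4S)-4-{[tert-butyl(dimethyl)silyl]oxy}-1-{(2S,3R)-2-[(1Z)-2-iodoprop-1-en-1-yl]-4-methylidene-5-oxooxolan-3-yl}-3-methyl-6-oxohex-2-en-1-yl (2E)-2-methylbut-2-enoate
Conditions: PPTS (0.3 equiv), acetone/H2O (10:1), 40 °C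
Reagents that add atoms: water, O
Why: Mild acid-catalysed acetal hydrolysis frees the C3 aldehyde; PPTS in wet acetone is too weak to cleave the secondary silyl ether or ionise the allylic tiglate.

Step 15
Reactants: 22 seco-aldehyde (name as in step 14)
Product: 23 (3aS,4R,5E,7S,9S,10Z,11aR)-7-{[tert-butyl(dimethyl)silyl]oxy}-9-hydroxy-6,10-dimethyl-3-methylidene-2-oxo-2,3,3a,4,7,8,9,11a-octahydrocyclodeca[b]furan-4-yl (2E)-2-methylbut-2-enoate
Conditions: CrCl2 (30 mol %), N-[2-(4-isopropyl-4,5-dihydro-1,3-oxazol-2-yl)-6-methylphenyl]methanesulfonamide (33 mol %, whichever enantiomer leads to the S carbinol at C3), 1,8-bis(dimethylamino)naphthalene (33 mol %), NiCl2(2,9-dimethyl-1,10-phenanthroline) (10 mol %), Mn powder (4 equiv), (C5H5)2ZrCl2 (1.5 equiv), LiCl (4 equiv), MeCN, rt; 22 added by syringe pump over 12 h (final 4 mM)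
Reagents that add atoms: none
Why: Proposed new method: a ligand-controlled, doubly catalytic nickel/chromium closure of a ten-membered carbocycle, in which zerovalent nickel (from the NiCl2 complex and Mn) inserts into the C4–I bond with retention of the Z-geometry, the alkenyl group passes to trivalent chromium carrying the chiral sulfonamide, and this alkenylchromium adds intramolecularly to the Re face of the C3 aldehyde inside the ligand pocket to give the 3S alkoxide, which (C5H5)2ZrCl2 takes over so that Mn can return chromium to the divalent state; slow addition keeps the monomer dilute while the catalyst stays concentrated, and the Z-alkene, the E-alkene and the trans-lactone pre-fold the chain; the closest known reaction type is the catalytic asymmetric Nozaki–Hiyama–Kishi coupling (intermolecular, and closures of large rings) together with the stoichiometric, uncontrolled Ni/Cr closure of ten-membered germacranolide rings, whereas catalyst control of the new carbinol centre in a medium-ring closure with a Z-trisubstituted alkenyl iodide has not been shown.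

Step 16
Reactants: 23 macrocyclic alcohol (name as in step 15)
Product: 24 (3aS,4R,5E,7S,9S,10Z,11aR)-9-(acetyloxy)-7-{[tert-butyl(dimethyl)silyl]oxy}-6,10-dimethyl-3-methylidene-2-oxo-2,3,3a,4,7,8,9,11a-octahydrocyclodeca[b]furan-4-yl (2E)-2-methylbut-2-enoate
Conditions: Ac2O, pyridine, DMAP (10 mol %), CH2Cl2, 0 °C to rt
Reagents that add atoms: acetic anhydride, CC(=O)OC(C)=O
Why: DMAP-catalysed acetylation of the only free hydroxyl (C3); the C1 silyl ether removes any ambiguity between the two allylic carbinols.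

Step 17
Reactants: 24 acetate (name as in step 16)
Product: 25 (3aS,4R,5E,7S,9S,10Z,11aR)-9-(acetyloxy)-7-hydroxy-6,10-dimethyl-3-methylidene-2-oxo-2,3,3a,4,7,8,9,11a-octahydrocyclodeca[b]furan-4-yl (2E)-2-methylbut-2-enoate (CNP0319825.6)
Conditions: HF·pyridine, pyridine, THF, 0 °C to rt
Reagents that add atoms: none
Why: Fluoride desilylation under buffered, non-basic conditions frees the C1 hydroxyl without 1,3-migration of the C3 acetate or attack on the α-methylene lactone.

## Compound list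

1 | but-2-yn-1-ol | CC#CCO | starting material
2 | sodium 2,2-bis(2-methoxyethoxy)-3-methyl-2,5-dihydro-1,2-oxaaluminol-2-uide (cyclic alkenylaluminate) | CC1=CCO[Al-]1(OCCOC)OCCOC.[Na+] | intermediate (not isolated)
3 | (2Z)-3-iodobut-2-en-1-ol | C/C(I)=C/CO | intermediate
4 | (2Z)-3-iodobut-2-enal | C/C(I)=C/C=O | intermediate
5 | (3S,4Z)-5-iodohexa-1,4-dien-3-ol | C=C[C@H](O)/C=C(/C)I | intermediate
6 | 2-(bromomethyl)prop-2-enoic acid | C=C(CBr)C(=O)O | starting material
7 | (3S,4Z)-5-iodohexa-1,4-dien-3-yl 2-(bromomethyl)prop-2-enoate | C=C[C@H](OC(=O)C(=C)CBr)/C=C(/C)I | intermediate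
8 | (5S)-3-(bromomethyl)-5-[(1Z)-2-iodoprop-1-en-1-yl]furan-2(5H)-one (fragment A) | O=C1O[C@H](/C=C(/C)I)C=C1CBr | intermediate
9 | methyl 3-oxobutanoate (methyl acetoacetate) | CC(=O)CC(=O)OC | starting material
10 | methyl (2E)-3-{[(trifluoromethyl)sulfonyl]oxy}but-2-enoate | COC(=O)/C=C(\C)OS(=O)(=O)C(F)(F)F | intermediate
11 | 3,3-dimethoxypropanenitrile | COC(OC)CC#N | starting material
12 | N-(diisobutylalumanyl)-3,3-dimethoxypropan-1-imine | COC(OC)CC=N[Al](CC(C)C)CC(C)C | intermediate (not isolated)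
13 | 3,3-dimethoxypropanal | COC(OC)CC=O | intermediate
14 | methyl (2E,4S)-4-hydroxy-6,6-dimethoxy-3-methylhex-2-enoate | COC(=O)/C=C(\C)[C@@H](O)CC(OC)OC | intermediate
15 | methyl (2E,4S)-4-{[tert-butyl(dimethyl)silyl]oxy}-6,6-dimethoxy-3-methylhex-2-enoate | COC(=O)/C=C(\C)[C@@H](O[Si](C)(C)C(C)(C)C)CC(OC)OC | intermediate
16 | (2E,4S)-4-{[tert-butyl(dimethyl)silyl]oxy}-6,6-dimethoxy-3-methylhex-2-en-1-ol | OC/C=C(\C)[C@@H](O[Si](C)(C)C(C)(C)C)CC(OC)OC | intermediate
17 | (2E,4S)-4-{[tert-butyl(dimethyl)silyl]oxy}-6,6-dimethoxy-3-methylhex-2-enal (fragment B) | O=C/C=C(\C)[C@@H](O[Si](C)(C)C(C)(C)C)CC(OC)OC | intermediate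
18 | bromido{[(5S)-5-[(1Z)-2-iodoprop-1-en-1-yl]-2-oxo-2,5-dihydrofuran-3-yl]methyl}zinc | Br[Zn]CC1=C[C@@H](/C=C(/C)I)OC1=O | intermediate (not isolated)
19 | (4R,5S)-4-[(1S,2E,4S)-4-{[tert-butyl(dimethyl)silyl]oxy}-1-hydroxy-6,6-dimethoxy-3-methylhex-2-en-1-yl]-5-[(1Z)-2-iodoprop-1-en-1-yl]-3-methylideneoxolan-2-one | C=C1C(=O)O[C@H](/C=C(/C)I)[C@H]1[C@@H](O)/C=C(\C)[C@@H](O[Si](C)(C)C(C)(C)C)CC(OC)OC | intermediate
20 | (2E)-2-methylbut-2-enoic acid (tiglic acid) | C/C=C(\C)C(=O)O | starting material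
21 | (1R,2E,4S)-4-{[tert-butyl(dimethyl)silyl]oxy}-1-{(2S,3R)-2-[(1Z)-2-iodoprop-1-en-1-yl]-4-methylidene-5-oxooxolan-3-yl}-6,6-dimethoxy-3-methylhex-2-en-1-yl (2E)-2-methylbut-2-enoate | C=C1C(=O)O[C@H](/C=C(/C)I)[C@H]1[C@H](OC(=O)/C(C)=C/C)/C=C(\C)[C@@H](O[Si](C)(C)C(C)(C)C)CC(OC)OC | intermediate
22 | (1R,2E,4S)-4-{[tert-butyl(dimethyl)silyl]oxy}-1-{(2S,3R)-2-[(1Z)-2-iodoprop-1-en-1-yl]-4-methylidene-5-oxooxolan-3-yl}-3-methyl-6-oxohex-2-en-1-yl (2E)-2-methylbut-2-enoate | C=C1C(=O)O[C@H](/C=C(/C)I)[C@H]1[C@H](OC(=O)/C(C)=C/C)/C=C(\C)[C@@H](O[Si](C)(C)C(C)(C)C)CC=O | intermediate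
23 | (3aS,4R,5E,7S,9S,10Z,11aR)-7-{[tert-butyl(dimethyl)silyl]oxy}-9-hydroxy-6,10-dimethyl-3-methylidene-2-oxo-2,3,3a,4,7,8,9,11a-octahydrocyclodeca[b]furan-4-yl (2E)-2-methylbut-2-enoate | C=C1C(=O)O[C@@H]2/C=C(/C)[C@@H](O)C[C@H](O[Si](C)(C)C(C)(C)C)/C(C)=C/[C@@H](OC(=O)/C(C)=C/C)[C@@H]12 | intermediate
24 | (3aS,4R,5E,7S,9S,10Z,11aR)-9-(acetyloxy)-7-{[tert-butyl(dimethyl)silyl]oxy}-6,10-dimethyl-3-methylidene-2-oxo-2,3,3a,4,7,8,9,11a-octahydrocyclodeca[b]furan-4-yl (2E)-2-methylbut-2-enoate | C=C1C(=O)O[C@@H]2/C=C(/C)[C@@H](OC(C)=O)C[C@H](O[Si](C)(C)C(C)(C)C)/C(C)=C/[C@@H](OC(=O)/C(C)=C/C)[C@@H]12 | intermediate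
25 | (3aS,4R,5E,7S,9S,10Z,11aR)-9-(acetyloxy)-7-hydroxy-6,10-dimethyl-3-methylidene-2-oxo-2,3,3a,4,7,8,9,11a-octahydrocyclodeca[b]furan-4-yl (2E)-2-methylbut-2-enoate | C=C1C(=O)O[C@@H]2/C=C(/C)[C@@H](OC(C)=O)C[C@H](O)/C(C)=C/[C@@H](OC(=O)/C(C)=C/C)[C@@H]12 | target

## Step count and risk

Total step count: 17.
Longest linear sequence: 11 steps (steps 1–5 then 12–17; the chains through steps 6, 8–11 and through steps 7, 8–11 are equally long).

Steps most likely to fail:

Step 15 (the proposed new step). The ring closure could lose to oligomerisation or to simple reduction of the C–I bond, and the ligand may be mismatched with the conformational bias of the folding chain, so that the 3R epimer dominates. The fallback sets out from 22 and uses only known chemistry. A stoichiometric, ligand-free closure with excess CrCl2 and NiCl2 (1 mol %) in degassed DMSO/THF at 2 mM, as known for ten-membered germacranolide rings, gives 23 together with its C3 epimer, (3aS,4R,5E,7S,9R,10Z,11aR)-7-{[tert-butyl(dimethyl)silyl]oxy}-9-hydroxy-6,10-dimethyl-3-methylidene-2-oxo-2,3,3a,4,7,8,9,11a-octahydrocyclodeca[b]furan-4-yl (2E)-2-methylbut-2-enoate F5. Dess–Martin periodinane then converts the mixture into the macrocyclic Z-enone, (3aR,4R,5E,7S,10Z,11aR)-7-{[tert-butyl(dimethyl)silyl]oxy}-6,10-dimethyl-3-methylidene-2,9-dioxo-2,3,3a,4,7,8,9,11a-octahydrocyclodeca[b]furan-4-yl (2E)-2-methylbut-2-enoate F6. Reduction with (R)-2-methyl-CBS-oxazaborolidine and catecholborane in toluene at −78 °C (alkenyl as the large group) gives the 3S alcohol, and the route is rejoined at 23.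

Step 13. The C8 carbinol is secondary, allylic and flanked by the branched C7, so the Mitsunobu reaction may be slow or give elimination or retention. The fallback sets out from 19. Dess–Martin oxidation gives the enone (4S,5S)-4-[(2E,4S)-4-{[tert-butyl(dimethyl)silyl]oxy}-6,6-dimethoxy-3-methylhex-2-enoyl]-5-[(1Z)-2-iodoprop-1-en-1-yl]-3-methylideneoxolan-2-one F3. Luche reduction (NaBH4, CeCl3·7H2O, MeOH, −78 °C), with Felkin–Anh attack anti to the C7–C6 bond, gives the 8R alcohol (4R,5S)-4-[(1R,2E,4S)-4-{[tert-butyl(dimethyl)silyl]oxy}-1-hydroxy-6,6-dimethoxy-3-methylhex-2-en-1-yl]-5-[(1Z)-2-iodoprop-1-en-1-yl]-3-methylideneoxolan-2-one F4. Yamaguchi esterification with 20 (2,4,6-trichlorobenzoyl chloride, Et3N, then DMAP, toluene) proceeds with retention, and the route is rejoined at 21.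

Step 3. The enantioselectivity of vinylzinc addition to a sensitive β-iodo Z-enal is uncertain, and the enal may isomerise. The fallback sets out from 4. CH2=CHMgBr in THF at −78 °C gives racemic (4Z)-5-iodohexa-1,4-dien-3-ol F1. Kinetic resolution with Candida antarctica lipase B and vinyl acetate in hexane acetylates the R enantiomer to (3R,4Z)-5-iodohexa-1,4-dien-3-yl acetate F2 and leaves the S alcohol (at most 50 %), which is separated by chromatography, and the route is rejoined at 5.

## Further compounds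

F1 | step 3 | (4Z)-5-iodohexa-1,4-dien-3-ol (racemic) | C=CC(O)/C=C(/C)I
F2 | step 3 | (3R,4Z)-5-iodohexa-1,4-dien-3-yl acetate | C=C[C@@H](OC(C)=O)/C=C(/C)I
F3 | step 13 | (4S,5S)-4-[(2E,4S)-4-{[tert-butyl(dimethyl)silyl]oxy}-6,6-dimethoxy-3-methylhex-2-enoyl]-5-[(1Z)-2-iodoprop-1-en-1-yl]-3-methylideneoxolan-2-one | C=C1C(=O)O[C@H](/C=C(/C)I)[C@H]1C(=O)/C=C(\C)[C@@H](O[Si](C)(C)C(C)(C)C)CC(OC)OC
F4 | step 13 | (4R,5S)-4-[(1R,2E,4S)-4-{[tert-butyl(dimethyl)silyl]oxy}-1-hydroxy-6,6-dimethoxy-3-methylhex-2-en-1-yl]-5-[(1Z)-2-iodoprop-1-en-1-yl]-3-methylideneoxolan-2-one | C=C1C(=O)O[C@H](/C=C(/C)I)[C@H]1[C@H](O)/C=C(\C)[C@@H](O[Si](C)(C)C(C)(C)C)CC(OC)OC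
F5 | step 15 | (3aS,4R,5E,7S,9R,10Z,11aR)-7-{[tert-butyl(dimethyl)silyl]oxy}-9-hydroxy-6,10-dimethyl-3-methylidene-2-oxo-2,3,3a,4,7,8,9,11a-octahydrocyclodeca[b]furan-4-yl (2E)-2-methylbut-2-enoate | C=C1C(=O)O[C@@H]2/C=C(/C)[C@H](O)C[C@H](O[Si](C)(C)C(C)(C)C)/C(C)=C/[C@@H](OC(=O)/C(C)=C/C)[C@@H]12
F6 | step 15 | (3aR,4R,5E,7S,10Z,11aR)-7-{[tert-butyl(dimethyl)silyl]oxy}-6,10-dimethyl-3-methylidene-2,9-dioxo-2,3,3a,4,7,8,9,11a-octahydrocyclodeca[b]furan-4-yl (2E)-2-methylbut-2-enoate | C=C1C(=O)O[C@@H]2/C=C(/C)C(=O)C[C@H](O[Si](C)(C)C(C)(C)C)/C(C)=C/[C@@H](OC(=O)/C(C)=C/C)[C@@H]12
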